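A small charge of free catalyst, 0.50 mM, works in a flask whose solid substrate goes into solution over minutes. I follow one molecule to its fork, where it ends either as target or as isomer of the product.

in all of them: free catalyst 0.50 mM

| flask | solid substrate | remark | time |
|---|---|---|---|
| cedar | 1 M | the very flask that is asked about, followed so far |  |
| maple | 1.5 M | run made earlier |  |
| flask | 1.0 M |  | 4.0 h |

cedar run (percent of the solid substrate charged)

| time / min | isomer of the product / % | target / % | solid substrate / % |
|---|---|---|---|
| 1.33 | 0.9 | 1.6 | 84.7 |
| 4.00 | 1.7 | 3.1 | 70.6 |
| 6.00 | 1.8 | 5.0 | 62.3 |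
| 10.0 | 6.6 | 8.1 | 55.7 |
| 15.0 | 8.4 | 7.9 | 51.7 |
| 20.0 | 9.6 | 10.3 | 48.8 |

maple run (percent of the solid substrate charged)

| time / h | isomer of the product / % | target / % | solid substrate / % |
|---|---|---|---|
| 0.333 | 7.0 | 5.7 | 65.8 |
| 0.500 | 5.8 | 4.3 | 63.1 |
| 0.833 | 9.9 | 9.8 | 60.2 |
| 1.33 | 12.5 | 8.7 | 58.4 |
| 2.50 | 13.1 | 10.3 | 56.7 |
| 4.00 | 15.5 | 11.4 | 51.5 |

(each reading ± 1 percentage point)

- share of isomer of the product in isomer of the product plus target at 2.0 min
- share of isomer of the product in isomer of the product plus target at 4.0 h
- which of isomer of the product and target there is more of at 4.0 h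

Cedar's first two readings, pooled, give an isomer share of 35.6%, which is my reading for 2.0 min.

At 20.0 min, cedar holds 19.9% of its charge as product. Maple at 0.333 h, counted on cedar's charge, holds 19.1%. The two match per litre, so I let maple's later gain stand for cedar's: 21.3% of the charge by 4.0 h.

Maple's first and last readings give that gain an isomer share of 59.9%. Added to cedar's last reading, this makes 54.2% isomer at 4.0 h.

The weak link is that this share rests on single readings with a scatter of 1 percentage point. Pooling maple's first two and last two readings reforges it as 57.5%. This is the late share, the chance that a molecule turning to product late ends as isomer, an instantaneous selectivity. I commit to 53.0%, with the isomer ahead.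

The forecast says 31% at 2.0 min and 55% at 4.0 h, with isomer of the product ahead, noting “later increments near 60%”. So it stands below my reading at 2.0 min and above my figure at 4.0 h.

    starting material ⇌ other conformer (K = 0.600, k = 0.00910 /s)
    starting material + free catalyst → free catalyst + target (k = 95.0 /M/s)
    free catalyst + other conformer → free catalyst + isomer of the product (k = 270 /M/s)
    solid substrate ⇌ starting material, rate k4*(cs4 - [starting material]) while solid is left; crystals form when [starting material] > cs4 (solubility = 0.210 M, k = 0.0130 /s)
    2 free catalyst → spent catalyst (k = 310 /M/s)

The flask gives 33.4% at 2.0 min and 58.7% at 4.0 h, with isomer of the product ahead at 23.5% against 16.5% of target. From 0.400 h to 4.00 h, the flask's gain is 62.8% isomer, beside the late share of 57.5% read from maple. The same flask charged with 0.25 M of solid substrate stands at 55.4% at 4.0 h, which is 91.3% of the way from its 33.4% at 2.0 min to the late share.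

The readings are calculated with made-up constants, and the scatter is random.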